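## Retrosynthetic overview

1. The C17 acetate and the C7=C8 alkene come from the kinetic enol triflate of a C8 ketone by hydroxymethyl Stille coupling. The C9 side chain comes from an aldol addition, dehydration and hydrogenation with an aldehyde made from (R)-3-methylglutaric acid monomethyl ester, which supplies C13.
2. Ring A is closed by ring-closing metathesis that forms the C2=C3 bond, followed by hydrogenation. The quaternary C10 comes from a Hosomi–Sakurai allylation anti to the C5 substituent. Ring B and C5 come from an organocatalytic Michael addition and aldol condensation.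
3. Feature that makes the key step possible: the allyl group on quaternary C10 (C1, C2) and the vinyl group on quaternary C4 (C3) sit trans on the neighbouring ring B carbons C10 and C5. This 1,7-diene is pre-organised by two quaternary carbons, so C2 and C3 close the six-membered ring A directly as the trans-decalin.
4. Order of ring formation: ring B (step 3), then ring A (step 10).

Key step: step 10

Remark: labdane numbering is used (C1–C10 decalin, C11–C16 side chain, C17 on C8). The target is read as the ent-labdane (5R,9S,10R,13R), with H-5 and H-9 cis to each other and trans to the C10 methyl. Compounds 1, 3 and 8 are taken as commercial.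

## Route

Step 1
Reactants: 1 methyl 3,3-dimethylpent-4-enoate
Product: 2 3,3-dimethylpent-4-enal
Conditions: i-Bu2AlH, CH2Cl2, −78 °C
Reagents that add atoms: none
Why: Partial reduction of the ester through the tetrahedral aluminium hemiacetal, which is stable at low temperature, should stop at the aldehyde (ester-to-aldehyde reduction).

Step 2
Reactants: 2 3,3-dimethylpent-4-enal; 3 but-3-en-2-one
Product: 4 (2R)-2-(2-methylbut-3-en-2-yl)-5-oxohexanal
Conditions: (R)-2-[diphenyl(trimethylsilyloxy)methyl]pyrrolidine (10 mol%), ethyl 3,4-dihydroxybenzoate (20 mol%), neat, 4 °C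
Reagents that add atoms: none
Why: Enamine-mediated organocatalytic Michael addition of the aldehyde to the vinyl ketone, in which the diarylmethyl group of the (R)-catalyst shields one face of the (E)-enamine so that C5 should be set as (2R).

Step 3
Reactants: 4 (2R)-2-(2-methylbut-3-en-2-yl)-5-oxohexanal
Product: 5 (4S)-4-(2-methylbut-3-en-2-yl)cyclohex-2-en-1-one
Conditions: LiOH (cat.), i-PrOH, rt
Reagents that add atoms: none
Why: Intramolecular aldol condensation of the methyl ketone onto the aldehyde closes ring B as the cyclohexenone under mild base, which should leave the C5 stereocentre (now γ to the carbonyl) untouched.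

Step 4
Reactants: 5 (4S)-4-(2-methylbut-3-en-2-yl)cyclohex-2-en-1-one
Product: 6 trimethyl{[(3R,4S)-3-methyl-4-(2-methylbut-3-en-2-yl)cyclohex-1-en-1-yl]oxy}silane
Conditions: MeMgBr, CuBr·SMe2 (5 mol%), Me3SiCl, DMPU, THF, −78 °C
Reagents that add atoms: methylmagnesium bromide C[Mg]Br; chlorotrimethylsilane C[Si](C)(C)Cl
Why: Copper-catalysed conjugate addition with in situ silyl trapping gives the regiodefined silyl enol ether, the methyl group entering anti to the C5 substituent (this centre is planarised again in step 5).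

Step 5
Reactants: 6 trimethyl{[(3R,4S)-3-methyl-4-(2-methylbut-3-en-2-yl)cyclohex-1-en-1-yl]oxy}silane
Product: 7 (4S)-3-methyl-4-(2-methylbut-3-en-2-yl)cyclohex-2-en-1-one
Conditions: Pd(OAc)2 (1.05 equiv), MeCN, rt
Reagents that add atoms: none
Why: Saegusa–Ito oxidation (palladium enolate, β-hydride elimination of H-10) regenerates the enone, which now carries the C10 methyl.

Step 6
Reactants: 8 (3R)-5-methoxy-3-methyl-5-oxopentanoic acid
Product: 9 methyl (3R)-5-hydroxy-3-methylpentanoate
Conditions: BH3·SMe2, THF, 0 °C to rt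
Reagents that add atoms: none
Why: Borane reduces the carboxylic acid chemoselectively in the presence of the methyl ester (acyloxyborane pathway).

Step 7
Reactants: 9 methyl (3R)-5-hydroxy-3-methylpentanoate
Product: 10 methyl (3R)-3-methyl-5-oxopentanoate
Conditions: Dess–Martin periodinane, CH2Cl2, rt
Reagents that add atoms: none
Why: Mild periodinane oxidation of the primary alcohol gives the aldehyde without touching the ester or the remote C13 stereocentre.

Step 8
Reactants: 7 (4S)-3-methyl-4-(2-methylbut-3-en-2-yl)cyclohex-2-en-1-one; 10 methyl (3R)-3-methyl-5-oxopentanoate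
Product: 12 methyl (3R)-5-hydroxy-3-methyl-5-[(2R,3R)-2-methyl-3-(2-methylbut-3-en-2-yl)-6-oxo-2-(prop-2-en-1-yl)cyclohexyl]pentanoate, via trichlorotitanium enolate 11 (not isolated)
Conditions: allyltrimethylsilane, TiCl4, CH2Cl2, −78 °C; then 10, −78 to −40 °C
Reagents that add atoms: allyltrimethylsilane C=CC[Si](C)(C)C
Why: Hosomi–Sakurai conjugate allylation of the TiCl4-activated enone should place the allyl group on C10 anti to the bulky C5 substituent (quaternary centre with the methyl cis to the C4 arm), and the regiodefined titanium enolate is intercepted at C9 by the aldehyde in a tandem aldol addition whose two new centres are erased in step 9.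

Step 9
Reactants: 12 methyl (3R)-5-hydroxy-3-methyl-5-[(2R,3R)-2-methyl-3-(2-methylbut-3-en-2-yl)-6-oxo-2-(prop-2-en-1-yl)cyclohexyl]pentanoate
Product: 13 methyl (3R)-3-methyl-5-[(2R,3R)-2-methyl-3-(2-methylbut-3-en-2-yl)-6-oxo-2-(prop-2-en-1-yl)cyclohexylidene]pentanoate
Conditions: MsCl, Et3N, CH2Cl2, 0 °C to rt
Reagents that add atoms: none
Why: Mesylation and E1cB elimination of the β-hydroxy ketone gives the exocyclic enone (aldol dehydration), whose alkene geometry is irrelevant because it is hydrogenated in step 11.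

Step 10
Reactants: 13 methyl (3R)-3-methyl-5-[(2R,3R)-2-methyl-3-(2-methylbut-3-en-2-yl)-6-oxo-2-(prop-2-en-1-yl)cyclohexylidene]pentanoate
Product: 14 methyl (3R)-3-methyl-5-[(4aR,8aR)-5,5,8a-trimethyl-2-oxo-3,4,4a,5,8,8a-hexahydronaphthalen-1(2H)-ylidene]pentanoate
Conditions: second-generation Grubbs catalyst (5 mol%), CH2Cl2 (0.005 M), 40 °C
Reagents that add atoms: none
Why: The ruthenium alkylidene loads onto the unhindered allyl terminus (C2), undergoes intramolecular [2+2] cycloaddition and cycloreversion with the vinyl group on quaternary C4 (C3), and expels ethene, which drives the closure. The closest known reaction type is ring-closing metathesis of 1,7-dienes to cyclohexenes that carry an allylic quaternary carbon. Ring A is closed as a six-membered ring by forming the C2=C3 bond between two arms fixed trans on the adjacent ring B carbons C5 and C10, so the trans ring fusion follows directly. No new stereocentre is created, and the configurations at C5 and C10 from steps 2 and 8 are carried into the decalin. The step needs selectivity for the two terminal alkenes over the trisubstituted, electron-poor exocyclic enone and for cyclisation over dimerisation, which the substitution pattern, the gem-dialkyl effect of C4 and C10 and high dilution should secure. Because C4 bears no allylic hydrogen, alkene migration on that side is excluded.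

Step 11
Reactants: 14 methyl (3R)-3-methyl-5-[(4aR,8aR)-5,5,8a-trimethyl-2-oxo-3,4,4a,5,8,8a-hexahydronaphthalen-1(2H)-ylidene]pentanoate
Product: 15 methyl (3R)-3-methyl-5-[(1S,4aR,8aR)-5,5,8a-trimethyl-2-oxodecahydronaphthalen-1-yl]pentanoate
Conditions: H2 (1 atm), Pd/C, EtOAc, rt
Reagents that add atoms: none
Why: Heterogeneous hydrogenation saturates the ring A alkene and the exocyclic enone, with hydrogen delivered to C9 from the face opposite the axial C10 methyl, so that H-9 should end cis to H-5 with the side chain equatorial, which is also expected to be the more stable C9 epimer.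

Step 12
Reactants: 15 methyl (3R)-3-methyl-5-[(1S,4aR,8aR)-5,5,8a-trimethyl-2-oxodecahydronaphthalen-1-yl]pentanoate
Product: 16 methyl (3R)-3-methyl-5-[(1S,4aR,8aR)-5,5,8a-trimethyl-2-(trifluoromethylsulfonyloxy)-1,4,4a,5,6,7,8,8a-octahydronaphthalen-1-yl]pentanoate
Conditions: LiN(SiMe3)2, THF, −78 °C; then PhNTf2, −78 to 0 °C
Reagents that add atoms: N-phenylbis(trifluoromethanesulfonimide) O=S(=O)(N(c1ccccc1)S(=O)(=O)C(F)(F)F)C(F)(F)F
Why: Kinetic deprotonation at the less hindered C7 methylene (rather than the tertiary C9–H or the less acidic ester) and O-triflation fix the alkene at C7=C8 (kinetic enol triflate formation).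

Step 13
Reactants: 16 methyl (3R)-3-methyl-5-[(1S,4aR,8aR)-5,5,8a-trimethyl-2-(trifluoromethylsulfonyloxy)-1,4,4a,5,6,7,8,8a-octahydronaphthalen-1-yl]pentanoate
Product: 17 methyl (3R)-5-[(1S,4aR,8aR)-2-(hydroxymethyl)-5,5,8a-trimethyl-1,4,4a,5,6,7,8,8a-octahydronaphthalen-1-yl]-3-methylpentanoate
Conditions: Bu3SnCH2OH, Pd(PPh3)4 (5 mol%), LiCl, 1,4-dioxane, 100 °C
Reagents that add atoms: (tributylstannyl)methanol OC[Sn](CCCC)(CCCC)CCCC
Why: Stille coupling of the vinyl triflate with the hydroxymethylstannane installs C17 on C8 with the alkene held at C7=C8 and leaves the side-chain ester untouched.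

Step 14
Reactants: 17 methyl (3R)-5-[(1S,4aR,8aR)-2-(hydroxymethyl)-5,5,8a-trimethyl-1,4,4a,5,6,7,8,8a-octahydronaphthalen-1-yl]-3-methylpentanoate
Product: 18 methyl (3R)-5-[(1S,4aR,8aR)-2-(acetoxymethyl)-5,5,8a-trimethyl-1,4,4a,5,6,7,8,8a-octahydronaphthalen-1-yl]-3-methylpentanoate
Conditions: Ac2O, pyridine, 4-(dimethylamino)pyridine (cat.), CH2Cl2, rt
Reagents that add atoms: acetic anhydride CC(=O)OC(C)=O
Why: Acetylation of the primary allylic alcohol gives the target.

## Compound list

1 | methyl 3,3-dimethylpent-4-enoate | COC(=O)CC(C)(C)C=C | starting material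
2 | 3,3-dimethylpent-4-enal | O=CCC(C)(C)C=C | intermediate
3 | but-3-en-2-one | CC(=O)C=C | starting material
4 | (2R)-2-(2-methylbut-3-en-2-yl)-5-oxohexanal | CC(=O)CC[C@H](C(C)(C)C=C)C=O | intermediate
5 | (4S)-4-(2-methylbut-3-en-2-yl)cyclohex-2-en-1-one | O=C1CC[C@H](C(C)(C)C=C)C=C1 | intermediate
6 | trimethyl{[(3R,4S)-3-methyl-4-(2-methylbut-3-en-2-yl)cyclohex-1-en-1-yl]oxy}silane | C[Si](C)(C)OC1=C[C@H](C)[C@@H](C(C)(C)C=C)CC1 | intermediate
7 | (4S)-3-methyl-4-(2-methylbut-3-en-2-yl)cyclohex-2-en-1-one | O=C1CC[C@H](C(C)(C)C=C)C(C)=C1 | intermediate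
8 | (3R)-5-methoxy-3-methyl-5-oxopentanoic acid ((R)-3-methylglutaric acid monomethyl ester) | COC(=O)C[C@H](C)CC(=O)O | starting material
9 | methyl (3R)-5-hydroxy-3-methylpentanoate | COC(=O)C[C@H](C)CCO | intermediate
10 | methyl (3R)-3-methyl-5-oxopentanoate | COC(=O)C[C@H](C)CC=O | intermediate
11 | trichloro{[(3R,4R)-3-methyl-4-(2-methylbut-3-en-2-yl)-3-(prop-2-en-1-yl)cyclohex-1-en-1-yl]oxy}titanium (trichlorotitanium enolate) | Cl[Ti](Cl)(Cl)OC1=C[C@](C)(CC=C)[C@@H](C(C)(C)C=C)CC1 | intermediate (not isolated)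
12 | methyl (3R)-5-hydroxy-3-methyl-5-[(2R,3R)-2-methyl-3-(2-methylbut-3-en-2-yl)-6-oxo-2-(prop-2-en-1-yl)cyclohexyl]pentanoate (epimer mixture at the carbinol carbon and at ring C-1) | COC(=O)C[C@H](C)CC(O)C1C(=O)CC[C@H](C(C)(C)C=C)[C@@]1(C)CC=C | intermediate
13 | methyl (3R)-3-methyl-5-[(2R,3R)-2-methyl-3-(2-methylbut-3-en-2-yl)-6-oxo-2-(prop-2-en-1-yl)cyclohexylidene]pentanoate (E/Z not controlled) | COC(=O)C[C@H](C)CC=C1C(=O)CC[C@H](C(C)(C)C=C)[C@@]1(C)CC=C | intermediate
14 | methyl (3R)-3-methyl-5-[(4aR,8aR)-5,5,8a-trimethyl-2-oxo-3,4,4a,5,8,8a-hexahydronaphthalen-1(2H)-ylidene]pentanoate (E/Z not controlled) | COC(=O)C[C@H](C)CC=C1C(=O)CC[C@@H]2C(C)(C)C=CC[C@@]12C | intermediate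
15 | methyl (3R)-3-methyl-5-[(1S,4aR,8aR)-5,5,8a-trimethyl-2-oxodecahydronaphthalen-1-yl]pentanoate | COC(=O)C[C@H](C)CC[C@@H]1C(=O)CC[C@@H]2C(C)(C)CCC[C@@]12C | intermediate
16 | methyl (3R)-3-methyl-5-[(1S,4aR,8aR)-5,5,8a-trimethyl-2-(trifluoromethylsulfonyloxy)-1,4,4a,5,6,7,8,8a-octahydronaphthalen-1-yl]pentanoate | COC(=O)C[C@H](C)CC[C@@H]1C(OS(=O)(=O)C(F)(F)F)=CC[C@@H]2C(C)(C)CCC[C@@]12C | intermediate
17 | methyl (3R)-5-[(1S,4aR,8aR)-2-(hydroxymethyl)-5,5,8a-trimethyl-1,4,4a,5,6,7,8,8a-octahydronaphthalen-1-yl]-3-methylpentanoate | COC(=O)C[C@H](C)CC[C@@H]1C(CO)=CC[C@@H]2C(C)(C)CCC[C@@]12C | intermediate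
18 | methyl (3R)-5-[(1S,4aR,8aR)-2-(acetoxymethyl)-5,5,8a-trimethyl-1,4,4a,5,6,7,8,8a-octahydronaphthalen-1-yl]-3-methylpentanoate | COC(=O)C[C@H](C)CC[C@@H]1C(COC(C)=O)=CC[C@@H]2C(C)(C)CCC[C@@]12C | target

## Step count and risks

Total step count: 14 steps. Longest linear sequence: 12 steps (steps 1–5 and 8–14).

**Step 8.** The allylsilane may add too slowly to the β-carbon, which is flanked by the tertiary-alkyl-bearing C5, so that TiCl4 degrades the enone instead. The titanium aldolate may also revert by retro-aldol during the tandem stage. The fallback uses an organocopper addition with silyl trapping and a separate Lewis-acid aldol. It sets out from 7: the allylcopper reagent made from allyllithium, CuI and LiCl is added in the presence of Me3SiCl (THF, −78 °C) to give the silyl enol ether trimethyl{[(3R,4R)-3-methyl-4-(2-methylbut-3-en-2-yl)-3-(prop-2-en-1-yl)cyclohex-1-en-1-yl]oxy}silane F1. Mukaiyama aldol addition of F1 to 10 (BF3·OEt2, CH2Cl2, −78 °C) comes back to the route at 12.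

**Step 10.** The propagating ruthenium carbene may be diverted by the conjugated exocyclic alkene or held by the ketone and ester carbonyls, so that oligomerisation through the allyl group outruns cyclisation. The fallback changes the order of events so that ring A is closed on a substrate with neither enone nor ester. It sets out from 7, which is converted as above into trimethyl{[(3R,4R)-3-methyl-4-(2-methylbut-3-en-2-yl)-3-(prop-2-en-1-yl)cyclohex-1-en-1-yl]oxy}silane F1. Ring-closing metathesis of F1 (second-generation Grubbs catalyst, CH2Cl2, 40 °C) should give the bicyclic silyl enol ether trimethyl{[(4aR,8aR)-5,5,8a-trimethyl-3,4,4a,5,8,8a-hexahydronaphthalen-2-yl]oxy}silane F2. Mukaiyama aldol addition of F2 to 10 (BF3·OEt2, CH2Cl2, −78 °C) gives methyl (3R)-5-hydroxy-3-methyl-5-[(4aR,8aR)-5,5,8a-trimethyl-2-oxo-1,2,3,4,4a,5,8,8a-octahydronaphthalen-1-yl]pentanoate F3, and its dehydration (MsCl, Et3N) comes back to the route at 14.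

**Step 2.** The β-quaternary aldehyde may form its enamine slowly, so that conversion stalls and the adduct loses enantiopurity on long exposure to the amine. The fallback replaces catalysis with a stoichiometric chiral auxiliary. It sets out from 2, which is condensed with (S)-1-amino-2-(methoxymethyl)pyrrolidine to the hydrazone (2S)-N-[(1E)-3,3-dimethylpent-4-en-1-ylidene]-2-(methoxymethyl)pyrrolidin-1-amine F4. Deprotonation (LiN(i-Pr)2, THF, −78 °C) and alkylation of the azaenolate with 2-(2-iodoethyl)-2-methyl-1,3-dioxolane at −100 °C should give (2S)-N-[(1E,2R)-3,3-dimethyl-2-[2-(2-methyl-1,3-dioxolan-2-yl)ethyl]pent-4-en-1-ylidene]-2-(methoxymethyl)pyrrolidin-1-amine F5, with the auxiliary controlling the new centre. Two-phase acidic hydrolysis (aqueous oxalic acid, then dilute HCl in THF) releases the aldehyde and the ketone and comes back to the route at 4.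

Further compounds

F1 | step 8 | trimethyl{[(3R,4R)-3-methyl-4-(2-methylbut-3-en-2-yl)-3-(prop-2-en-1-yl)cyclohex-1-en-1-yl]oxy}silane | C[Si](C)(C)OC1=C[C@](C)(CC=C)[C@@H](C(C)(C)C=C)CC1
F2 | step 10 | trimethyl{[(4aR,8aR)-5,5,8a-trimethyl-3,4,4a,5,8,8a-hexahydronaphthalen-2-yl]oxy}silane | C[Si](C)(C)OC1=C[C@]2(C)CC=CC(C)(C)[C@H]2CC1
F3 | step 10 | methyl (3R)-5-hydroxy-3-methyl-5-[(4aR,8aR)-5,5,8a-trimethyl-2-oxo-1,2,3,4,4a,5,8,8a-octahydronaphthalen-1-yl]pentanoate (epimer mixture at the carbinol carbon and at ring C-1) | COC(=O)C[C@H](C)CC(O)C1C(=O)CC[C@@H]2C(C)(C)C=CC[C@@]12C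
F4 | step 2 | (2S)-N-[(1E)-3,3-dimethylpent-4-en-1-ylidene]-2-(methoxymethyl)pyrrolidin-1-amine | COC[C@@H]1CCCN1/N=C/CC(C)(C)C=C
F5 | step 2 | (2S)-N-[(1E,2R)-3,3-dimethyl-2-[2-(2-methyl-1,3-dioxolan-2-yl)ethyl]pent-4-en-1-ylidene]-2-(methoxymethyl)pyrrolidin-1-amine | CC1(CC[C@H](C(C)(C)C=C)/C=N/N2CCC[C@H]2COC)OCCO1
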